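**Retrosynthetic overview**
- Last C–C bond: the ring quaternary carbon to the side-chain CH2, made by a visible-light photoredox addition of a ring tertiary radical (from a caesium oxalate) to the terminal 1,3-diene of the complete, acetylated side chain.
- Side-chain dienyl acetate: methyl stereocentre bought in (S)-citronellal; the carbinol set by chelation-controlled alkynylation of (R)-glyceraldehyde acetonide; E-trisubstituted alkene by Zr-catalysed carboalumination and Pd vinylation.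
- Ring piece: the only carbocycle is bought intact as (1S,2S,4R)-limonene-1,2-diol, so no ring-forming step is needed; its tertiary carbinol is a target stereocentre and its isopropenyl centre relays the configuration of the three-carbon arm before being erased.
- Ring elaboration: aldol condensation and conjugate reduction (arm), MeCeCl2 addition and oxalate (radical precursor), allylic oxidation and alkene migration (Z-enal); final step is desilylation.

Assumption: (S)-citronellal, (R)-2,3-O-isopropylideneglyceraldehyde, (1S,2S,4R)-limonene-1,2-diol and 3-[(tert-butyldiphenylsilyl)oxy]propanal are taken as commercial.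

**Route**

Step 1
Reactants: 1 (S)-citronellal
Product: 2 (3S)-3,7-dimethyloct-6-en-1-yne
Conditions: C4F9SO2F, P2-Et phosphazene base, DMF, −20 → 25 °C
Reagents that add atoms: none
Why: One-pot enol nonaflate formation and base-induced β-elimination (aldehyde-to-alkyne conversion without added carbon) leaves the bought β-stereocentre untouched.

Step 2
Reactants: 2 (3S)-3,7-dimethyloct-6-en-1-yne; 3 (R)-2,3-O-isopropylideneglyceraldehyde
Product: 4 (1R,4S)-1-[(4R)-2,2-dimethyl-1,3-dioxolan-4-yl]-4,8-dimethylnon-7-en-2-yn-1-ol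
Conditions: n-BuLi, Et2O, −78 °C; ZnBr2; then 3, −78 → 0 °C
Reagents that add atoms: none
Why: Chelation-controlled (Cram chelate) addition of the alkynylzinc bromide to the α-alkoxy aldehyde: zinc bridges the carbonyl and the dioxolane oxygen and the nucleophile enters opposite the CH2O arm, so the bought dioxolane centre sets the new carbinol as R (syn adduct).

Step 3
Reactants: 4 (1R,4S)-1-[(4R)-2,2-dimethyl-1,3-dioxolan-4-yl]-4,8-dimethylnon-7-en-2-yn-1-ol
Product: 5 (1R,2E,4S)-1-[(4R)-2,2-dimethyl-1,3-dioxolan-4-yl]-4,8-dimethylnona-2,7-dien-1-ol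
Conditions: LiAlH4, THF, 0 → 45 °C
Reagents that add atoms: none
Why: Hydroxyl-directed trans-hydroalumination of the propargylic alcohol gives only the E-alkene and leaves the acetal and the remote trisubstituted alkene alone.

Step 4
Reactants: 5 (1R,2E,4S)-1-[(4R)-2,2-dimethyl-1,3-dioxolan-4-yl]-4,8-dimethylnona-2,7-dien-1-ol
Product: 6 tert-butyl{[(1R,2E,4S)-1-[(4R)-2,2-dimethyl-1,3-dioxolan-4-yl]-4,8-dimethylnona-2,7-dien-1-yl]oxy}dimethylsilane
Conditions: TBSCl, imidazole, DMF, 25 °C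
Reagents that add atoms: tert-butyldimethylsilyl chloride, CC(C)(C)[Si](C)(C)Cl
Why: Standard silylation of the secondary allylic alcohol protects the carbinol for the following carbonyl and organometallic steps.

Step 5
Reactants: 6 tert-butyl{[(1R,2E,4S)-1-[(4R)-2,2-dimethyl-1,3-dioxolan-4-yl]-4,8-dimethylnona-2,7-dien-1-yl]oxy}dimethylsilane
Product: 7 (2R,3E,5S)-2-[(tert-butyldimethylsilyl)oxy]-5,9-dimethyldeca-3,8-dienal
Conditions: H5IO6, EtOAc, 25 °C
Reagents that add atoms: none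
Why: Periodic acid hydrolyses the terminal acetonide and cleaves the 1,2-diol in one pot (Malaprade glycol cleavage) under non-basic conditions, so the adjacent silyloxy centre is not epimerised.

Step 6
Reactants: 7 (2R,3E,5S)-2-[(tert-butyldimethylsilyl)oxy]-5,9-dimethyldeca-3,8-dienal
Product: 8 tert-butyl{[(3R,4E,6S)-6,10-dimethylundeca-4,9-dien-1-yn-3-yl]oxy}dimethylsilane
Conditions: TMSCHN2, LiN(i-Pr)2, THF, −78 → 0 °C
Reagents that add atoms: (trimethylsilyl)diazomethane, C[Si](C)(C)C=[N+]=[N-]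
Why: Colvin rearrangement (Peterson-type olefination to a diazoalkene, loss of N2, 1,2-hydride shift of the alkylidene carbene) gives the terminal alkyne at −78 °C, cold enough to keep the sensitive α-silyloxy aldehyde configurationally intact.

Step 7
Reactants: 8 tert-butyl{[(3R,4E,6S)-6,10-dimethylundeca-4,9-dien-1-yn-3-yl]oxy}dimethylsilane
Product: 10 tert-butyldimethyl{[(3E,5R,6E,8S)-4,8,12-trimethyltrideca-1,3,6,11-tetraen-5-yl]oxy}silane, via alkenylalane 9 (not isolated)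
Conditions: Me3Al, Cp2ZrCl2 (20 mol %), CH2Cl2, 0 → 25 °C; then vinyl bromide, Pd(PPh3)4 (5 mol %), ZnCl2 (cat.), THF, 25 °C
Reagents that add atoms: trimethylaluminium, C[Al](C)C; vinyl bromide, C=CBr
Why: Negishi zirconium-catalysed syn-carboalumination puts methyl on the internal and aluminium on the terminal alkyne carbon, and Negishi cross-coupling of the alkenylalane proceeds with retention, fixing the E-trisubstituted alkene of the diene.

Step 8
Reactants: 10 tert-butyldimethyl{[(3E,5R,6E,8S)-4,8,12-trimethyltrideca-1,3,6,11-tetraen-5-yl]oxy}silane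
Product: 11 (3E,5R,6E,8S)-4,8,12-trimethyltrideca-1,3,6,11-tetraen-5-ol
Conditions: TBAF, THF, 0 °C
Reagents that add atoms: none
Why: Fluoride desilylation under basic conditions frees the doubly allylic alcohol without ionising it.

Step 9
Reactants: 11 (3E,5R,6E,8S)-4,8,12-trimethyltrideca-1,3,6,11-tetraen-5-ol
Product: 12 (3E,5R,6E,8S)-4,8,12-trimethyltrideca-1,3,6,11-tetraen-5-yl acetate
Conditions: Ac2O, pyridine, DMAP (cat.), CH2Cl2, 0 °C
Reagents that add atoms: acetic anhydride, CC(=O)OC(C)=O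
Why: DMAP-catalysed O-acylation installs the acetate of the target with retention at the carbinol.

Step 10
Reactants: 13 (1S,2S,4R)-1-methyl-4-(prop-1-en-2-yl)cyclohexane-1,2-diol
Product: 14 (2S,5R)-2-hydroxy-2-methyl-5-(prop-1-en-2-yl)cyclohexan-1-one
Conditions: IBX, EtOAc, 75 °C
Reagents that add atoms: none
Why: IBX oxidises the secondary hydroxyl of the 1,2-diol to the ketone without glycol cleavage, and the bought tertiary carbinol centre is untouched.

Step 11
Reactants: 14 (2S,5R)-2-hydroxy-2-methyl-5-(prop-1-en-2-yl)cyclohexan-1-one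
Product: 15 (2S,5R)-2-methyl-5-(prop-1-en-2-yl)-2-[(triethylsilyl)oxy]cyclohexan-1-one
Conditions: TESOTf, 2,6-lutidine, CH2Cl2, −78 → 0 °C
Reagents that add atoms: triethylsilyl trifluoromethanesulfonate, CC[Si](CC)(CC)OS(=O)(=O)C(F)(F)F
Why: Silyl triflate silylation of the hindered tertiary α-hydroxy ketone gives a bulky ether that later shields one ring face.

Step 12
Reactants: 15 (2S,5R)-2-methyl-5-(prop-1-en-2-yl)-2-[(triethylsilyl)oxy]cyclohexan-1-one; 16 3-[(tert-butyldiphenylsilyl)oxy]propanal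
Product: 19 (2S,5S,6E)-6-{3-[(tert-butyldiphenylsilyl)oxy]propylidene}-2-methyl-5-(prop-1-en-2-yl)-2-[(triethylsilyl)oxy]cyclohexan-1-one, via lithium aldolate 17 (not isolated), via mesylate 18 (not isolated)
Conditions: LiN(i-Pr)2, THF, −78 °C; 16; then MsCl, −78 → 0 °C; Et3N, 25 °C
Reagents that add atoms: none
Why: Directed aldol addition of the only possible lithium enolate, in situ mesylation and E1cB elimination (aldol condensation) bring in the three-carbon arm as the E-alkylidene ketone.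

Step 13
Reactants: 19 (2S,5S,6E)-6-{3-[(tert-butyldiphenylsilyl)oxy]propylidene}-2-methyl-5-(prop-1-en-2-yl)-2-[(triethylsilyl)oxy]cyclohexan-1-one
Product: 21 (2S,5R,6R)-6-{3-[(tert-butyldiphenylsilyl)oxy]propyl}-2-methyl-5-(prop-1-en-2-yl)-2-[(triethylsilyl)oxy]cyclohexan-1-one, via silyl enol ether 20 (not isolated)
Conditions: [(Ph3P)CuH]6 (5 mol %), PhMe2SiH, toluene, 25 °C; then TBAF, AcOH, THF, −78 °C
Reagents that add atoms: none
Why: Copper hydride 1,4-hydrosilylation (Stryker-type conjugate reduction) gives the silyl enol ether, and kinetic protonation of the fluoride-released enolate occurs anti to the pseudo-axial isopropenyl group, so the bought ring centres place the arm cis to isopropenyl and to the silyloxy group.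

Step 14
Reactants: 21 (2S,5R,6R)-6-{3-[(tert-butyldiphenylsilyl)oxy]propyl}-2-methyl-5-(prop-1-en-2-yl)-2-[(triethylsilyl)oxy]cyclohexan-1-one
Product: 23 methyl (2S,5R,6R)-6-{3-[(tert-butyldiphenylsilyl)oxy]propyl}-1,2-dimethyl-5-(prop-1-en-2-yl)-2-[(triethylsilyl)oxy]cyclohexyl oxalate (both C-1 epimers), via cerium alkoxide 22 (not isolated)
Conditions: MeLi, CeCl3, THF, −78 °C; then ClC(O)CO2Me, −78 → 0 °C
Reagents that add atoms: methyllithium, [Li]C; methyl chlorooxoacetate, COC(=O)C(Cl)=O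
Why: The weakly basic organocerium reagent (Imamoto addition) adds to the hindered, enolisable ketone without epimerising the α-centre and the alkoxide is acylated in the same flask; the configuration at the new carbinol is irrelevant because this carbon becomes a radical in step 18.

Step 15
Reactants: 23 methyl (2S,5R,6R)-6-{3-[(tert-butyldiphenylsilyl)oxy]propyl}-1,2-dimethyl-5-(prop-1-en-2-yl)-2-[(triethylsilyl)oxy]cyclohexyl oxalate
Product: 25 methyl (2S,5R,6R)-6-{3-[(tert-butyldiphenylsilyl)oxy]propyl}-1,2-dimethyl-5-(3-oxoprop-1-en-2-yl)-2-[(triethylsilyl)oxy]cyclohexyl oxalate, via allylic alcohol 24 (not isolated)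
Conditions: SeO2 (20 mol %), t-BuOOH, CH2Cl2, 25 °C; then Dess–Martin periodinane, NaHCO3, 25 °C
Reagents that add atoms: tert-butyl hydroperoxide, CC(C)(C)OO
Why: Sharpless–Umbreit allylic oxidation (ene reaction then 2,3-sigmatropic shift) hydroxylates the methyl group of the only alkene, and Dess–Martin oxidation of the crude allylic alcohol gives the 2-substituted acrolein.

Step 16
Reactants: 25 methyl (2S,5R,6R)-6-{3-[(tert-butyldiphenylsilyl)oxy]propyl}-1,2-dimethyl-5-(3-oxoprop-1-en-2-yl)-2-[(triethylsilyl)oxy]cyclohexyl oxalate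
Product: 26 methyl (2S,5Z,6R)-6-{3-[(tert-butyldiphenylsilyl)oxy]propyl}-1,2-dimethyl-5-(1-oxopropan-2-ylidene)-2-[(triethylsilyl)oxy]cyclohexyl oxalate
Conditions: RuHCl(CO)(PPh3)3 (5 mol %), toluene, 80 °C
Reagents that add atoms: none
Why: Ruthenium hydride addition and β-hydride elimination (alkene isomerisation into the tetrasubstituted conjugated position) run under thermodynamic control, which puts the small formyl group syn to the substituted ring carbon and the methyl group syn to the ring CH2 (allylic 1,3-strain), giving the Z-enal and erasing the isopropenyl-bearing centre after its relay work.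

Step 17
Reactants: 26 methyl (2S,5Z,6R)-6-{3-[(tert-butyldiphenylsilyl)oxy]propyl}-1,2-dimethyl-5-(1-oxopropan-2-ylidene)-2-[(triethylsilyl)oxy]cyclohexyl oxalate
Product: 27 caesium 2-{[(2S,5Z,6R)-6-{3-[(tert-butyldiphenylsilyl)oxy]propyl}-1,2-dimethyl-5-(1-oxopropan-2-ylidene)-2-[(triethylsilyl)oxy]cyclohexyl]oxy}-2-oxoacetate
Conditions: CsOH·H2O (1.0 equiv), THF/H2O, 25 °C
Reagents that add atoms: caesium hydroxide, [Cs+].[OH-]
Why: Selective saponification of the unhindered methyl ester of the mixed oxalate gives the bench-stable caesium oxalate radical precursor.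

Step 18
Reactants: 27 caesium 2-{[(2S,5Z,6R)-6-{3-[(tert-butyldiphenylsilyl)oxy]propyl}-1,2-dimethyl-5-(1-oxopropan-2-ylidene)-2-[(triethylsilyl)oxy]cyclohexyl]oxy}-2-oxoacetate; 12 (3E,5R,6E,8S)-4,8,12-trimethyltrideca-1,3,6,11-tetraen-5-yl acetate
Product: 28 (3E,5R,6E,8S)-1-[(1S,2S,5Z,6R)-6-{3-[(tert-butyldiphenylsilyl)oxy]propyl}-1,2-dimethyl-5-(1-oxopropan-2-ylidene)-2-[(triethylsilyl)oxy]cyclohexyl]-4,8,12-trimethyltrideca-3,6,11-trien-5-yl acetate
Conditions: Ru(bpz)3(PF6)2 (2 mol %; bpz = 2,2'-bipyrazine), 2,4,6-(i-Pr)3C6H2SH (20 mol %), H2O (10 equiv), 12 (1.5 equiv), DME/DMF 3:1, 450 nm LEDs, 25 °C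
Reagents that add atoms: none
Why: Proposed new method: the photoexcited divalent ruthenium complex (triplet energy too low to sensitise the diene) oxidises the oxalate, double loss of CO2 gives the tertiary ring radical, this adds to the terminal CH2 of the 1,3-diene, and the resulting allyl radical takes a hydrogen atom from the arenethiol at its less hindered terminus while the thiyl radical is reduced back by the monovalent ruthenium complex, so the quaternary carbon is formed with the E-trisubstituted alkene kept, the diene approaching the planar radical anti to both the silyloxy group and the three-carbon arm and therefore cis to the neighbouring methyl group; the closest known reaction type is the photoredox Giese addition of tertiary alkyl oxalate radicals to electron-poor alkenes, extended here to radical 1,2-hydroalkylation of an unactivated diene.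

Step 19
Reactants: 28 (3E,5R,6E,8S)-1-[(1S,2S,5Z,6R)-6-{3-[(tert-butyldiphenylsilyl)oxy]propyl}-1,2-dimethyl-5-(1-oxopropan-2-ylidene)-2-[(triethylsilyl)oxy]cyclohexyl]-4,8,12-trimethyltrideca-3,6,11-trien-5-yl acetate
Product: 29 (3E,5R,6E,8S)-1-[(1S,2S,5Z,6R)-2-hydroxy-6-(3-hydroxypropyl)-1,2-dimethyl-5-(1-oxopropan-2-ylidene)cyclohexyl]-4,8,12-trimethyltrideca-3,6,11-trien-5-yl acetate (CNP0259235.1)
Conditions: HF·pyridine, pyridine, THF, 0 → 25 °C
Reagents that add atoms: none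
Why: Buffered HF·pyridine desilylation removes the tertiary triethylsilyl and the primary tert-butyldiphenylsilyl ether while the allylic acetate and the enal survive, giving the target.

**Compound list**

1 | (S)-citronellal, (3S)-3,7-dimethyloct-6-enal | O=CC[C@@H](C)CCC=C(C)C | starting material
2 | (3S)-3,7-dimethyloct-6-en-1-yne | C#C[C@@H](C)CCC=C(C)C | intermediate
3 | (R)-2,3-O-isopropylideneglyceraldehyde, (4R)-2,2-dimethyl-1,3-dioxolane-4-carbaldehyde | O=C[C@H]1COC(C)(C)O1 | starting material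
4 | (1R,4S)-1-[(4R)-2,2-dimethyl-1,3-dioxolan-4-yl]-4,8-dimethylnon-7-en-2-yn-1-ol | O[C@H](C#C[C@@H](C)CCC=C(C)C)[C@H]1COC(C)(C)O1 | intermediate
5 | (1R,2E,4S)-1-[(4R)-2,2-dimethyl-1,3-dioxolan-4-yl]-4,8-dimethylnona-2,7-dien-1-ol | O[C@H](/C=C/[C@@H](C)CCC=C(C)C)[C@H]1COC(C)(C)O1 | intermediate
6 | tert-butyl{[(1R,2E,4S)-1-[(4R)-2,2-dimethyl-1,3-dioxolan-4-yl]-4,8-dimethylnona-2,7-dien-1-yl]oxy}dimethylsilane | CC(C)(C)[Si](C)(C)O[C@H](/C=C/[C@@H](C)CCC=C(C)C)[C@H]1COC(C)(C)O1 | intermediate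
7 | (2R,3E,5S)-2-[(tert-butyldimethylsilyl)oxy]-5,9-dimethyldeca-3,8-dienal | O=C[C@H](O[Si](C)(C)C(C)(C)C)/C=C/[C@@H](C)CCC=C(C)C | intermediate
8 | tert-butyl{[(3R,4E,6S)-6,10-dimethylundeca-4,9-dien-1-yn-3-yl]oxy}dimethylsilane | C#C[C@H](O[Si](C)(C)C(C)(C)C)/C=C/[C@@H](C)CCC=C(C)C | intermediate
9 | {(1E,3R,4E,6S)-3-[(tert-butyldimethylsilyl)oxy]-2,6,10-trimethylundeca-1,4,9-trien-1-yl}dimethylalane | C[Al](C)/C=C(\C)[C@H](O[Si](C)(C)C(C)(C)C)/C=C/[C@@H](C)CCC=C(C)C | intermediate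
10 | tert-butyldimethyl{[(3E,5R,6E,8S)-4,8,12-trimethyltrideca-1,3,6,11-tetraen-5-yl]oxy}silane | C=C/C=C(\C)[C@H](O[Si](C)(C)C(C)(C)C)/C=C/[C@@H](C)CCC=C(C)C | intermediate
11 | (3E,5R,6E,8S)-4,8,12-trimethyltrideca-1,3,6,11-tetraen-5-ol | C=C/C=C(\C)[C@H](O)/C=C/[C@@H](C)CCC=C(C)C | intermediate
12 | (3E,5R,6E,8S)-4,8,12-trimethyltrideca-1,3,6,11-tetraen-5-yl acetate | C=C/C=C(\C)[C@H](OC(C)=O)/C=C/[C@@H](C)CCC=C(C)C | intermediate
13 | (1S,2S,4R)-1-methyl-4-(prop-1-en-2-yl)cyclohexane-1,2-diol, (1S,2S,4R)-limonene-1,2-diol | C[C@]1(O)CC[C@@H](C(C)=C)C[C@@H]1O | starting material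
14 | (2S,5R)-2-hydroxy-2-methyl-5-(prop-1-en-2-yl)cyclohexan-1-one | C[C@]1(O)CC[C@@H](C(C)=C)CC1=O | intermediate
15 | (2S,5R)-2-methyl-5-(prop-1-en-2-yl)-2-[(triethylsilyl)oxy]cyclohexan-1-one | C[C@]1(O[Si](CC)(CC)CC)CC[C@@H](C(C)=C)CC1=O | intermediate
16 | 3-[(tert-butyldiphenylsilyl)oxy]propanal | O=CCCO[Si](c1ccccc1)(c1ccccc1)C(C)(C)C | starting material
17 | lithium 3-[(tert-butyldiphenylsilyl)oxy]-1-[(3S,6R)-3-methyl-2-oxo-6-(prop-1-en-2-yl)-3-[(triethylsilyl)oxy]cyclohexyl]propan-1-olate (diastereomer mixture at the two new centres) | [Li+].C[C@]1(O[Si](CC)(CC)CC)CC[C@@H](C(C)=C)C(C([O-])CCO[Si](c2ccccc2)(c2ccccc2)C(C)(C)C)C1=O | intermediate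
18 | 3-[(tert-butyldiphenylsilyl)oxy]-1-[(3S,6R)-3-methyl-2-oxo-6-(prop-1-en-2-yl)-3-[(triethylsilyl)oxy]cyclohexyl]propyl methanesulfonate (diastereomer mixture) | C[C@]1(O[Si](CC)(CC)CC)CC[C@@H](C(C)=C)C(C(OS(C)(=O)=O)CCO[Si](c2ccccc2)(c2ccccc2)C(C)(C)C)C1=O | intermediate
19 | (2S,5S,6E)-6-{3-[(tert-butyldiphenylsilyl)oxy]propylidene}-2-methyl-5-(prop-1-en-2-yl)-2-[(triethylsilyl)oxy]cyclohexan-1-one | C[C@]1(O[Si](CC)(CC)CC)CC[C@@H](C(C)=C)/C(=C\CCO[Si](c2ccccc2)(c2ccccc2)C(C)(C)C)C1=O | intermediate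
20 | {[(3S,6S)-2-{3-[(tert-butyldiphenylsilyl)oxy]propyl}-6-methyl-3-(prop-1-en-2-yl)-6-[(triethylsilyl)oxy]cyclohex-1-en-1-yl]oxy}dimethyl(phenyl)silane | C[C@]1(O[Si](CC)(CC)CC)CC[C@@H](C(C)=C)C(CCCO[Si](c2ccccc2)(c2ccccc2)C(C)(C)C)=C1O[Si](C)(C)c1ccccc1 | intermediate
21 | (2S,5R,6R)-6-{3-[(tert-butyldiphenylsilyl)oxy]propyl}-2-methyl-5-(prop-1-en-2-yl)-2-[(triethylsilyl)oxy]cyclohexan-1-one | C[C@]1(O[Si](CC)(CC)CC)CC[C@@H](C(C)=C)[C@@H](CCCO[Si](c2ccccc2)(c2ccccc2)C(C)(C)C)C1=O | intermediate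
22 | {[(2S,5R,6R)-6-{3-[(tert-butyldiphenylsilyl)oxy]propyl}-1,2-dimethyl-5-(prop-1-en-2-yl)-2-[(triethylsilyl)oxy]cyclohexyl]oxy}cerium dichloride (both C-1 epimers) | C[C@]1(O[Si](CC)(CC)CC)CC[C@@H](C(C)=C)[C@@H](CCCO[Si](c2ccccc2)(c2ccccc2)C(C)(C)C)C1(C)O[Ce](Cl)Cl | intermediate
23 | methyl (2S,5R,6R)-6-{3-[(tert-butyldiphenylsilyl)oxy]propyl}-1,2-dimethyl-5-(prop-1-en-2-yl)-2-[(triethylsilyl)oxy]cyclohexyl oxalate (both C-1 epimers) | C[C@]1(O[Si](CC)(CC)CC)CC[C@@H](C(C)=C)[C@@H](CCCO[Si](c2ccccc2)(c2ccccc2)C(C)(C)C)C1(C)OC(=O)C(=O)OC | intermediate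
24 | methyl (2S,5R,6R)-6-{3-[(tert-butyldiphenylsilyl)oxy]propyl}-5-(3-hydroxyprop-1-en-2-yl)-1,2-dimethyl-2-[(triethylsilyl)oxy]cyclohexyl oxalate (both C-1 epimers) | C[C@]1(O[Si](CC)(CC)CC)CC[C@@H](C(=C)CO)[C@@H](CCCO[Si](c2ccccc2)(c2ccccc2)C(C)(C)C)C1(C)OC(=O)C(=O)OC | intermediate
25 | methyl (2S,5R,6R)-6-{3-[(tert-butyldiphenylsilyl)oxy]propyl}-1,2-dimethyl-5-(3-oxoprop-1-en-2-yl)-2-[(triethylsilyl)oxy]cyclohexyl oxalate (both C-1 epimers) | C[C@]1(O[Si](CC)(CC)CC)CC[C@@H](C(=C)C=O)[C@@H](CCCO[Si](c2ccccc2)(c2ccccc2)C(C)(C)C)C1(C)OC(=O)C(=O)OC | intermediate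
26 | methyl (2S,5Z,6R)-6-{3-[(tert-butyldiphenylsilyl)oxy]propyl}-1,2-dimethyl-5-(1-oxopropan-2-ylidene)-2-[(triethylsilyl)oxy]cyclohexyl oxalate (both C-1 epimers) | C[C@]1(O[Si](CC)(CC)CC)CC/C(=C(\C)C=O)[C@@H](CCCO[Si](c2ccccc2)(c2ccccc2)C(C)(C)C)C1(C)OC(=O)C(=O)OC | intermediate
27 | caesium 2-{[(2S,5Z,6R)-6-{3-[(tert-butyldiphenylsilyl)oxy]propyl}-1,2-dimethyl-5-(1-oxopropan-2-ylidene)-2-[(triethylsilyl)oxy]cyclohexyl]oxy}-2-oxoacetate (both C-1 epimers) | [Cs+].C[C@]1(O[Si](CC)(CC)CC)CC/C(=C(\C)C=O)[C@@H](CCCO[Si](c2ccccc2)(c2ccccc2)C(C)(C)C)C1(C)OC(=O)C([O-])=O | intermediate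
28 | (3E,5R,6E,8S)-1-[(1S,2S,5Z,6R)-6-{3-[(tert-butyldiphenylsilyl)oxy]propyl}-1,2-dimethyl-5-(1-oxopropan-2-ylidene)-2-[(triethylsilyl)oxy]cyclohexyl]-4,8,12-trimethyltrideca-3,6,11-trien-5-yl acetate | C[C@]1(O[Si](CC)(CC)CC)CC/C(=C(\C)C=O)[C@@H](CCCO[Si](c2ccccc2)(c2ccccc2)C(C)(C)C)[C@]1(C)CC/C=C(\C)[C@H](OC(C)=O)/C=C/[C@@H](C)CCC=C(C)C | intermediate
29 | (3E,5R,6E,8S)-1-[(1S,2S,5Z,6R)-2-hydroxy-6-(3-hydroxypropyl)-1,2-dimethyl-5-(1-oxopropan-2-ylidene)cyclohexyl]-4,8,12-trimethyltrideca-3,6,11-trien-5-yl acetate (CNP0259235.1) | C[C@]1(O)CC/C(=C(\C)C=O)[C@@H](CCCO)[C@]1(C)CC/C=C(\C)[C@H](OC(C)=O)/C=C/[C@@H](C)CCC=C(C)C | target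

**Step count**

Total steps: 19 (side chain 1–9, ring piece 10–17, union 18, deprotection 19).
Longest linear sequence: 11 steps (steps 1–9, 18, 19); the ring branch is 10 steps (10–19).

**Three steps most likely to fail**

1. Step 18 (the proposed new radical addition to the diene). Possible failures are slow addition of the hindered tertiary radical to an unactivated diene, 1,5-hydrogen transfer within the radical, or poor facial selectivity. The fallback uses known chemistry, sets out from 27 (with enyne 8 as partner) and comes back at 29.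
 - Known photoredox Giese addition of 27 to methyl acrylate (Ir[dF(CF3)ppy]2(dtbbpy)PF6, DME/DMF, H2O, blue LEDs) gives the methyl ester F1.
 - LiOH in THF/H2O gives the acid F2.
 - N-hydroxyphthalimide and N,N'-diisopropylcarbodiimide give the redox-active ester F3.
 - In parallel, 8 is carboaluminated as in step 7 but quenched with I2 to give the vinyl iodide F4.
 - Nickel-electrocatalytic decarboxylative alkenylation of F3 with F4 (NiCl2·6H2O, 2,2'-bipyridine, AgNO3, zinc anode, DMF) forms the sp3–sp2 bond and gives the silyl-protected coupling product F5.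
 - HF·pyridine in pyridine at 0 °C removes the allylic tert-butyldimethylsilyl and the tertiary triethylsilyl groups but not the primary tert-butyldiphenylsilyl ether, giving the diol F6.
 - Ac2O/pyridine acylates only the secondary allylic hydroxyl, giving the acetate F7.
 - TBAF buffered with AcOH then gives 29.

2. Step 13 (arm configuration by kinetic protonation; the cis ketone is the less stable epimer). The fallback replaces protonation by tethered C–C bond formation, sets out from 14 and comes back at 21.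
 - Acryloyl chloride, Et3N and DMAP give the acrylate F8.
 - LiN(SiMe3)2 in THF (−78 → 0 °C) triggers an intramolecular Michael addition of the ketone enolate to the tethered acrylate, giving the bridged keto lactone F9; the tether forces the new bond onto the face of the tertiary oxygen.
 - LiAlH4 reduces lactone and ketone to the triol F10.
 - TBDPSCl and imidazole give the primary silyl ether F11.
 - Dess–Martin periodinane gives the hydroxy ketone F12.
 - TESOTf and 2,6-lutidine give 21.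

3. Step 16 (alkene migration to the tetrasubstituted Z-enal; risks are incomplete migration and an E/Z mixture). The fallback builds the enal by a different sequence, sets out from 23, bypasses steps 15 and 16 and comes back at 26.
 - mCPBA with NaHCO3 epoxidises the isopropenyl group to the epoxide F13.
 - BF3·OEt2 at −78 °C (Meinwald rearrangement) gives the α-methyl aldehyde F14.
 - IBX in DMSO at 70 °C dehydrogenates it to the conjugated enal 26.

Further compounds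
F1 | step 18 | methyl 3-[(1S,2S,5Z,6R)-6-{3-[(tert-butyldiphenylsilyl)oxy]propyl}-1,2-dimethyl-5-(1-oxopropan-2-ylidene)-2-[(triethylsilyl)oxy]cyclohexyl]propanoate | C[C@]1(O[Si](CC)(CC)CC)CC/C(=C(\C)C=O)[C@@H](CCCO[Si](c2ccccc2)(c2ccccc2)C(C)(C)C)[C@]1(C)CCC(=O)OC
F2 | step 18 | 3-[(1S,2S,5Z,6R)-6-{3-[(tert-butyldiphenylsilyl)oxy]propyl}-1,2-dimethyl-5-(1-oxopropan-2-ylidene)-2-[(triethylsilyl)oxy]cyclohexyl]propanoic acid | C[C@]1(O[Si](CC)(CC)CC)CC/C(=C(\C)C=O)[C@@H](CCCO[Si](c2ccccc2)(c2ccccc2)C(C)(C)C)[C@]1(C)CCC(=O)O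
F3 | step 18 | 1,3-dioxoisoindolin-2-yl 3-[(1S,2S,5Z,6R)-6-{3-[(tert-butyldiphenylsilyl)oxy]propyl}-1,2-dimethyl-5-(1-oxopropan-2-ylidene)-2-[(triethylsilyl)oxy]cyclohexyl]propanoate | C[C@]1(O[Si](CC)(CC)CC)CC/C(=C(\C)C=O)[C@@H](CCCO[Si](c2ccccc2)(c2ccccc2)C(C)(C)C)[C@]1(C)CCC(=O)ON1C(=O)c2ccccc2C1=O
F4 | step 18 | tert-butyl{[(1E,3R,4E,6S)-1-iodo-2,6,10-trimethylundeca-1,4,9-trien-3-yl]oxy}dimethylsilane | I/C=C(\C)[C@H](O[Si](C)(C)C(C)(C)C)/C=C/[C@@H](C)CCC=C(C)C
F5 | step 18 | tert-butyl{[(3E,5R,6E,8S)-1-[(1S,2S,5Z,6R)-6-{3-[(tert-butyldiphenylsilyl)oxy]propyl}-1,2-dimethyl-5-(1-oxopropan-2-ylidene)-2-[(triethylsilyl)oxy]cyclohexyl]-4,8,12-trimethyltrideca-3,6,11-trien-5-yl]oxy}dimethylsilane | C[C@]1(O[Si](CC)(CC)CC)CC/C(=C(\C)C=O)[C@@H](CCCO[Si](c2ccccc2)(c2ccccc2)C(C)(C)C)[C@]1(C)CC/C=C(\C)[C@H](O[Si](C)(C)C(C)(C)C)/C=C/[C@@H](C)CCC=C(C)C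
F6 | step 18 | (3E,5R,6E,8S)-1-[(1S,2S,5Z,6R)-6-{3-[(tert-butyldiphenylsilyl)oxy]propyl}-2-hydroxy-1,2-dimethyl-5-(1-oxopropan-2-ylidene)cyclohexyl]-4,8,12-trimethyltrideca-3,6,11-trien-5-ol | C[C@]1(O)CC/C(=C(\C)C=O)[C@@H](CCCO[Si](c2ccccc2)(c2ccccc2)C(C)(C)C)[C@]1(C)CC/C=C(\C)[C@H](O)/C=C/[C@@H](C)CCC=C(C)C
F7 | step 18 | (3E,5R,6E,8S)-1-[(1S,2S,5Z,6R)-6-{3-[(tert-butyldiphenylsilyl)oxy]propyl}-2-hydroxy-1,2-dimethyl-5-(1-oxopropan-2-ylidene)cyclohexyl]-4,8,12-trimethyltrideca-3,6,11-trien-5-yl acetate | C[C@]1(O)CC/C(=C(\C)C=O)[C@@H](CCCO[Si](c2ccccc2)(c2ccccc2)C(C)(C)C)[C@]1(C)CC/C=C(\C)[C@H](OC(C)=O)/C=C/[C@@H](C)CCC=C(C)C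
F8 | step 13 | (1S,4R)-1-methyl-2-oxo-4-(prop-1-en-2-yl)cyclohexyl prop-2-enoate | C[C@]1(OC(=O)C=C)CC[C@@H](C(C)=C)CC1=O
F9 | step 13 | (1S,6R,7R)-1-methyl-7-(prop-1-en-2-yl)-2-oxabicyclo[4.3.1]decane-3,10-dione | C[C@@]12CC[C@@H](C(C)=C)[C@@H](CCC(=O)O1)C2=O
F10 | step 13 | (2S,5R,6R)-6-(3-hydroxypropyl)-2-methyl-5-(prop-1-en-2-yl)cyclohexane-1,2-diol (both C-1 epimers) | C[C@]1(O)CC[C@@H](C(C)=C)[C@@H](CCCO)C1O
F11 | step 13 | (2S,5R,6R)-6-{3-[(tert-butyldiphenylsilyl)oxy]propyl}-2-methyl-5-(prop-1-en-2-yl)cyclohexane-1,2-diol (both C-1 epimers) | C[C@]1(O)CC[C@@H](C(C)=C)[C@@H](CCCO[Si](c2ccccc2)(c2ccccc2)C(C)(C)C)C1O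
F12 | step 13 | (2S,5R,6R)-6-{3-[(tert-butyldiphenylsilyl)oxy]propyl}-2-hydroxy-2-methyl-5-(prop-1-en-2-yl)cyclohexan-1-one | C[C@]1(O)CC[C@@H](C(C)=C)[C@@H](CCCO[Si](c2ccccc2)(c2ccccc2)C(C)(C)C)C1=O
F13 | step 16 | methyl (2S,5R,6R)-6-{3-[(tert-butyldiphenylsilyl)oxy]propyl}-1,2-dimethyl-5-(2-methyloxiran-2-yl)-2-[(triethylsilyl)oxy]cyclohexyl oxalate (epimer mixture at C-1 and at the oxirane) | C[C@]1(O[Si](CC)(CC)CC)CC[C@@H](C2(C)CO2)[C@@H](CCCO[Si](c3ccccc3)(c3ccccc3)C(C)(C)C)C1(C)OC(=O)C(=O)OC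
F14 | step 16 | methyl (2S,5R,6R)-6-{3-[(tert-butyldiphenylsilyl)oxy]propyl}-1,2-dimethyl-5-(1-oxopropan-2-yl)-2-[(triethylsilyl)oxy]cyclohexyl oxalate (epimer mixture at C-1 and at the aldehyde α-carbon) | C[C@]1(O[Si](CC)(CC)CC)CC[C@@H](C(C)C=O)[C@@H](CCCO[Si](c2ccccc2)(c2ccccc2)C(C)(C)C)C1(C)OC(=O)C(=O)OC
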